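**Retrosynthetic overview**
- Ring C is the only ring built (rings A and B are bought as arenes). It is closed last by forming the O1–C2 ether bond: an enantioselective 6-endo oxa-Michael addition of the 2'-phenol onto a 2'-hydroxy-α-aryl enone, with catalyst-controlled protonation of the resulting enol setting C3 as R.
- The enone comes from α-methylenation of the bis-prenylated 2,4,4'-trihydroxydeoxybenzoin (C2 from formaldehyde).
- Both prenyl groups are installed together by a double Suzuki–Miyaura coupling on the dibromo-deoxybenzoin.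
- The dibromo-deoxybenzoin comes from Friedel–Crafts acylation of 4-bromoresorcinol with (3-bromo-4-hydroxyphenyl)acetic acid.
- No protecting groups; four steps. The target is the (3R)-isoflavanone.

Assumption: the facial sense of the new acid-catalysed ring closure cannot be predicted with certainty; the two mirror-image acids are equally available, and the one that furnishes the 3R product, as judged from the first run, is used.

**Step 1**
Reactants: 1 4-bromobenzene-1,3-diol (4-bromoresorcinol); 2 2-(3-bromo-4-hydroxyphenyl)acetic acid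
Product: 3 1-(5-bromo-2,4-dihydroxyphenyl)-2-(3-bromo-4-hydroxyphenyl)ethan-1-one
Conditions: BF3·OEt2 (neat, solvent and Lewis acid), 85 °C, 4 h; then aq NaOAc, 0 °C
Reagents that add atoms: none
Why: BF3-mediated Friedel–Crafts (Nencki-type) C-acylation of the resorcinol goes to C6, the only open position ortho to one hydroxyl and para to the other, giving the hydrogen-bonded 2-hydroxyaryl ketone; no stereocentre is formed.

**Step 2**
Reactants: 3 1-(5-bromo-2,4-dihydroxyphenyl)-2-(3-bromo-4-hydroxyphenyl)ethan-1-one; 4 4,4,5,5-tetramethyl-2-(3-methylbut-2-en-1-yl)-1,3,2-dioxaborolane (prenylboronic acid pinacol ester, 3 equiv)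
Product: 5 1-[2,4-dihydroxy-5-(3-methylbut-2-en-1-yl)phenyl]-2-[4-hydroxy-3-(3-methylbut-2-en-1-yl)phenyl]ethan-1-one
Conditions: PdCl2(IPent)(3-chloropyridine) (5 mol%; IPent = 1,3-bis[2,6-di(pentan-3-yl)phenyl]imidazol-2-ylidene), K3PO4 (7 equiv), THF/H2O 4:1, degassed, 65 °C, 16 h; then pH 5 buffer
Reagents that add atoms: none
Why: Double Suzuki–Miyaura sp2–sp3 coupling in which the very bulky carbene ligand on zerovalent palladium drives reductive elimination at the unsubstituted allyl terminus, so the linear prenyl arene (not the 1,1-dimethylallyl isomer) forms, while the free phenols are carried as phenoxides by the extra base; no stereocentre is formed.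

**Step 3**
Reactants: 5 1-[2,4-dihydroxy-5-(3-methylbut-2-en-1-yl)phenyl]-2-[4-hydroxy-3-(3-methylbut-2-en-1-yl)phenyl]ethan-1-one
Product: 7 1-[2,4-dihydroxy-5-(3-methylbut-2-en-1-yl)phenyl]-2-[4-hydroxy-3-(3-methylbut-2-en-1-yl)phenyl]prop-2-en-1-one, via Mannich base 6 (not isolated)
Conditions: (CH2O)n (1.5 equiv), i-Pr2NH2+ CF3CO2– (1.0 equiv), CF3CO2H (10 mol%), THF, 55 °C, 2–4 h; cold pH 6 wash, short silica plug, used the same day
Reagents that add atoms: formaldehyde (as paraformaldehyde), C=O
Why: Mannich methylenation, in which the ketone enol adds to the iminium formed in situ and the hindered amine is then lost by β-elimination, run under mildly acidic conditions where the carbonyl-chelated 2-hydroxyl is too poor a nucleophile to close the ring; no stereocentre is kept (6 is racemic and transient).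

**Step 4**
Reactants: 7 1-[2,4-dihydroxy-5-(3-methylbut-2-en-1-yl)phenyl]-2-[4-hydroxy-3-(3-methylbut-2-en-1-yl)phenyl]prop-2-en-1-one
Product: 9 (3R)-7-hydroxy-3-[4-hydroxy-3-(3-methylbut-2-en-1-yl)phenyl]-6-(3-methylbut-2-en-1-yl)-2,3-dihydro-4H-chromen-4-one, via enol 8 (not isolated)
Conditions: TRIP [3,3'-bis(2,4,6-triisopropylphenyl)-1,1'-binaphthyl-2,2'-diyl hydrogen phosphate] (10 mol%, the enantiomer that gives 3R), PhMe/CH2Cl2 3:1 (0.02 M), −20 °C, 24–48 h; cold filtration through silica
Reagents that add atoms: none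
Why: Proposed new method: a chiral phosphoric acid-catalysed intramolecular oxa-Michael addition/enantioselective protonation cascade, in which the acid hydrogen-bonds the enone carbonyl through P–OH and the 2'-phenol through P=O, the phenol adds 6-endo-trig to the unsubstituted CH2 terminus to form the O1–C2 bond, and the same acid, still bound to the 4-hydroxy-2H-chromene (enol 8), delivers the proton to the Si face of C3 inside the pocket of the 3,3'-aryl groups to give 3R; the weak acid leaves the prenyl groups and free phenols untouched and, unlike an amine catalyst, cannot racemise the α-aryl ketone through its enolate; the closest known reaction types are Brønsted acid-catalysed conjugate addition/enantioselective protonation cascades of α-substituted vinyl ketones (aza- and sulfa-Michael/protonation, asymmetric Nazarov cyclisation with enol protonation) and the racemic amine-mediated closure of 2'-hydroxy-α-methylenedeoxybenzoins to isoflavanones.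

**Compound list**
1 | 4-bromobenzene-1,3-diol (4-bromoresorcinol) | Oc1ccc(Br)c(O)c1 | starting material
2 | 2-(3-bromo-4-hydroxyphenyl)acetic acid | OC(=O)Cc1ccc(O)c(Br)c1 | starting material
3 | 1-(5-bromo-2,4-dihydroxyphenyl)-2-(3-bromo-4-hydroxyphenyl)ethan-1-one | O=C(Cc1ccc(O)c(Br)c1)c1cc(Br)c(O)cc1O | intermediate
4 | 4,4,5,5-tetramethyl-2-(3-methylbut-2-en-1-yl)-1,3,2-dioxaborolane | CC(C)=CCB1OC(C)(C)C(C)(C)O1 | starting material
5 | 1-[2,4-dihydroxy-5-(3-methylbut-2-en-1-yl)phenyl]-2-[4-hydroxy-3-(3-methylbut-2-en-1-yl)phenyl]ethan-1-one | O=C(Cc1ccc(O)c(CC=C(C)C)c1)c1cc(CC=C(C)C)c(O)cc1O | intermediate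
6 | racemic 3-(diisopropylamino)-1-[2,4-dihydroxy-5-(3-methylbut-2-en-1-yl)phenyl]-2-[4-hydroxy-3-(3-methylbut-2-en-1-yl)phenyl]propan-1-one (Mannich base, not isolated) | CC(C)N(CC(C(=O)c1cc(CC=C(C)C)c(O)cc1O)c1ccc(O)c(CC=C(C)C)c1)C(C)C | intermediate
7 | 1-[2,4-dihydroxy-5-(3-methylbut-2-en-1-yl)phenyl]-2-[4-hydroxy-3-(3-methylbut-2-en-1-yl)phenyl]prop-2-en-1-one | C=C(C(=O)c1cc(CC=C(C)C)c(O)cc1O)c1ccc(O)c(CC=C(C)C)c1 | intermediate
8 | 3-[4-hydroxy-3-(3-methylbut-2-en-1-yl)phenyl]-6-(3-methylbut-2-en-1-yl)-2H-chromene-4,7-diol (enol, not isolated) | OC1=C(c2ccc(O)c(CC=C(C)C)c2)COc2cc(O)c(CC=C(C)C)cc21 | intermediate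
9 | (3R)-7-hydroxy-3-[4-hydroxy-3-(3-methylbut-2-en-1-yl)phenyl]-6-(3-methylbut-2-en-1-yl)-2,3-dihydro-4H-chromen-4-one | CC(C)=CCc1cc([C@@H]2COc3cc(O)c(CC=C(C)C)cc3C2=O)ccc1O | target

**Totals**
Total step count: 4. Longest linear sequence: 4.

**Three steps most likely to fail**

1. Step 4 (the proposed new ring closure). Risks: uncatalysed cyclisation, or enol protonation by the substrate's own phenols, would lower the ee; base on work-up would racemise C3. First remedies are other 3,3'-aryl groups on the acid, higher dilution and lower temperature, with the ee raised by crystallisation.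
Fallback (known chemistry), setting out from 5 and coming back at 9. Compound 5 is heated with N,N-dimethylformamide dimethyl acetal (THF, 60 °C) to give the isoflavone 7-hydroxy-3-[4-hydroxy-3-(3-methylbut-2-en-1-yl)phenyl]-6-(3-methylbut-2-en-1-yl)-4H-chromen-4-one F1. Both phenols are silylated (TBSCl, imidazole, DMF) to give the bis-silyl isoflavone F2. Asymmetric transfer hydrogenation with dynamic kinetic resolution (RuCl[(R,R)-TsDPEN](p-cymene), HCO2H/Et3N 5:2, EtOAc, 40 °C) gives the cis-(3R,4R)-isoflavan-4-ol F3. Dess–Martin periodinane (CH2Cl2, NaHCO3, 0 °C) re-oxidises C4 without touching C3 and gives the (3R)-bis-silyl isoflavanone F4. HF·pyridine (THF/pyridine, 0 °C) removes the silyl groups under non-basic conditions and gives 9.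

2. Step 3 (methylenation of the free triol). Risks: aminomethylation or hydroxymethylation of the phenol rings (C3 of ring A, the free ortho position of ring B), premature racemic closure of 7 to the isoflavanone, and dimerisation of the α-aryl enone on standing.
Fallback, setting out from 5 and coming back at 7. The three phenols are silylated (TBSCl, imidazole, DMAP, DMF, 50 °C) to give the tris-silyl deoxybenzoin F5. The phenol-free ketone is methylenated under standard conditions (bis(dimethylamino)methane, Ac2O, THF, 40 °C) to the tris-silyl enone F6, which can be purified and stored. HF·pyridine (THF/pyridine, −10 to 0 °C) then releases 7 under acidic, non-cyclising conditions, and the washed solution goes straight into step 4.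

3. Step 2 (double prenylation of the unprotected dibromide). Risks: slow oxidative addition into the phenoxide-bearing bromides, protodebromination, mono-coupling, and some branched (1,1-dimethylallyl) product.
Fallback, setting out from 3 and coming back at 5. Compound 3 is treated with MOMCl/i-Pr2NEt (CH2Cl2, 0 to 40 °C) to give the tris(methoxymethyl) ether F7. A neutral double Stille coupling with tributyl(3-methylbut-2-en-1-yl)stannane (Pd(PPh3)4, DMF, 100 °C) gives the bis-prenylated tris(methoxymethyl) ether F8. Brief treatment with 3 M HCl in MeOH (40 °C) removes the three acetals at this achiral stage and gives 5.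

**Further compounds**
F1 | step 4 | 7-hydroxy-3-[4-hydroxy-3-(3-methylbut-2-en-1-yl)phenyl]-6-(3-methylbut-2-en-1-yl)-4H-chromen-4-one | CC(C)=CCc1cc(-c2coc3cc(O)c(CC=C(C)C)cc3c2=O)ccc1O
F2 | step 4 | 7-[(tert-butyldimethylsilyl)oxy]-3-{4-[(tert-butyldimethylsilyl)oxy]-3-(3-methylbut-2-en-1-yl)phenyl}-6-(3-methylbut-2-en-1-yl)-4H-chromen-4-one | CC(C)=CCc1cc(-c2coc3cc(O[Si](C)(C)C(C)(C)C)c(CC=C(C)C)cc3c2=O)ccc1O[Si](C)(C)C(C)(C)C
F3 | step 4 | (3R,4R)-7-[(tert-butyldimethylsilyl)oxy]-3-{4-[(tert-butyldimethylsilyl)oxy]-3-(3-methylbut-2-en-1-yl)phenyl}-6-(3-methylbut-2-en-1-yl)-3,4-dihydro-2H-chromen-4-ol (cis) | CC(C)=CCc1cc([C@@H]2COc3cc(O[Si](C)(C)C(C)(C)C)c(CC=C(C)C)cc3[C@@H]2O)ccc1O[Si](C)(C)C(C)(C)C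
F4 | step 4 | (3R)-7-[(tert-butyldimethylsilyl)oxy]-3-{4-[(tert-butyldimethylsilyl)oxy]-3-(3-methylbut-2-en-1-yl)phenyl}-6-(3-methylbut-2-en-1-yl)-2,3-dihydro-4H-chromen-4-one | CC(C)=CCc1cc([C@@H]2COc3cc(O[Si](C)(C)C(C)(C)C)c(CC=C(C)C)cc3C2=O)ccc1O[Si](C)(C)C(C)(C)C
F5 | step 3 | 1-{2,4-bis[(tert-butyldimethylsilyl)oxy]-5-(3-methylbut-2-en-1-yl)phenyl}-2-{4-[(tert-butyldimethylsilyl)oxy]-3-(3-methylbut-2-en-1-yl)phenyl}ethan-1-one | CC(C)=CCc1cc(CC(=O)c2cc(CC=C(C)C)c(O[Si](C)(C)C(C)(C)C)cc2O[Si](C)(C)C(C)(C)C)ccc1O[Si](C)(C)C(C)(C)C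
F6 | step 3 | 1-{2,4-bis[(tert-butyldimethylsilyl)oxy]-5-(3-methylbut-2-en-1-yl)phenyl}-2-{4-[(tert-butyldimethylsilyl)oxy]-3-(3-methylbut-2-en-1-yl)phenyl}prop-2-en-1-one | C=C(C(=O)c1cc(CC=C(C)C)c(O[Si](C)(C)C(C)(C)C)cc1O[Si](C)(C)C(C)(C)C)c1ccc(O[Si](C)(C)C(C)(C)C)c(CC=C(C)C)c1
F7 | step 2 | 1-[5-bromo-2,4-bis(methoxymethoxy)phenyl]-2-[3-bromo-4-(methoxymethoxy)phenyl]ethan-1-one | COCOc1ccc(CC(=O)c2cc(Br)c(OCOC)cc2OCOC)cc1Br
F8 | step 2 | 1-[2,4-bis(methoxymethoxy)-5-(3-methylbut-2-en-1-yl)phenyl]-2-[4-(methoxymethoxy)-3-(3-methylbut-2-en-1-yl)phenyl]ethan-1-one | COCOc1ccc(CC(=O)c2cc(CC=C(C)C)c(OCOC)cc2OCOC)cc1CC=C(C)C
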